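**Plan**

- Cuts, in retrosynthetic order: acetates, C11=C20 and C6–Cl/C5=C16 adjustments; C1–C2 (ring closure); C9–C10 (vinyl-lithium + aldehyde); C4–O and C7–O (two epoxide openings); C3=C4 and C7=C8 (two Wittig reactions).
- Forward: γ-lactone (C7–O) → dihydropyran (C4–O–C8) → ring A joined at C9–C10 → oxocane and ten-membered ring closed by C1–C2 → chloride, exocyclic methylene, acetates.
- Enabling feature: the cis-fused dihydropyran–lactone carries its C4 and C8 arms cis, so the C2 aldehyde sits over the ring-A enone C11(=O)–C10=C1. A C2 ketyl adds to the β-carbon C1, and the enone carbonyl is left as the C11 ketone for the methylene.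
- Stereochemistry: C17 from (R)-lactate (SN2 inversion); C7/C8 from Sharpless epoxidation (D-(−)-DET) with inversion at C7; C3/C4 from Sharpless epoxidation (L-(+)-DET) with inversion at C4; C14 from CBS reduction; C9 from Cornforth-type addition; C1, C2, C10 in the ring closure; C6 from exo-face ene chlorination.

Key step: step 25

Remark: briarane numbering is used for locants (ring A = C1, C10–C14; C15 on C1; C16 on C5; C17 bears methyl C18; C19 = lactone C=O; C20 on C11). Compounds 1, 3, 6 and 21 are taken as commercial.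

**Route**

Step 1
Reactants: 1 tert-butyl (R)-lactate
Product: 2 lactate triflate
Conditions: Tf2O, 2,6-lutidine, CH2Cl2, −78 → 0 °C
Reagents that add atoms: triflic anhydride, O=S(=O)(OS(=O)(=O)C(F)(F)F)C(F)(F)F
Why: O-sulfonylation of the secondary alcohol (triflate formation) does not touch the stereocentre, so the future C17 keeps the lactate configuration.

Step 2
Reactants: 2 lactate triflate; 3 methyl (triphenylphosphoranylidene)acetate (2 equiv)
Product: 5 succinate ylide, via phosphonium triflate 4 (not isolated)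
Conditions: CH2Cl2, 0 °C → rt
Reagents that add atoms: none
Why: SN2 C-alkylation of the stabilised ylide by the α-triflyloxy ester should go with inversion and set C17, and transylidation by the second equivalent of 3 gives the new stabilised ylide.

Step 3
Reactants: 6 4-methylfuran-2(5H)-one
Product: 7 lactol
Conditions: DIBAL-H (1.05 equiv), CH2Cl2, −78 °C; Rochelle salt
Reagents that add atoms: none
Why: DIBAL half-reduction of a lactone to the lactol; the ring fixes the later C5=C6 double bond as Z.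

Step 4
Reactants: 7 lactol; 5 succinate ylide
Product: 8 hydroxy dienyl succinate
Conditions: toluene, 80 °C
Reagents that add atoms: none
Why: Wittig olefination of the open hydroxy-enal form with the trisubstituted stabilised ylide should give the E-alkylidene succinate (C6 trans to the C9 ester) under neutral conditions that leave C17 and the Z alkene untouched.

Step 5
Reactants: 8 hydroxy dienyl succinate
Product: 9 TES ether
Conditions: TESCl, imidazole, CH2Cl2, 0 °C
Reagents that add atoms: chlorotriethylsilane, CC[Si](Cl)(CC)CC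
Why: silylation masks the C4 allylic alcohol so that only the C9 alcohol can direct the coming epoxidation.

Step 6
Reactants: 9 TES ether
Product: 10 allylic alcohol
Conditions: DIBAL-H (2.2 equiv), CH2Cl2, −78 °C
Reagents that add atoms: none
Why: chemoselective DIBAL reduction of the methyl ester beside the hindered tert-butyl ester should give the C9 allylic alcohol.

Step 7
Reactants: 10 allylic alcohol
Product: 11 epoxy alcohol
Conditions: Ti(OiPr)4, D-(−)-DET, t-BuOOH, 4 Å MS, CH2Cl2, −20 °C
Reagents that add atoms: tert-butyl hydroperoxide, CC(C)(C)OO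
Why: Sharpless asymmetric epoxidation of the 2,3-disubstituted E-allylic alcohol; the tartrate sets C8 (retained) and the C7 epoxide carbon (2R,3R), and only the hydroxyl-bearing alkene reacts.

Step 8
Reactants: 11 epoxy alcohol
Product: 13 triol lactone, via silyl lactone 12 (not isolated)
Conditions: CSA (0.3 equiv), CH2Cl2, −20 → 0 °C; then MeOH, rt
Reagents that add atoms: none
Why: acid-promoted epoxy-ester lactonisation: the tert-butyl ester carbonyl opens the activated epoxide at the allylic C7 with inversion and loses isobutene, giving the γ-lactone and the free C8 tertiary alcohol; methanolysis then removes the TES group.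

Step 9
Reactants: 13 triol lactone
Product: 15 dienal, via enal 14 (not isolated)
Conditions: MnO2, CH2Cl2, rt; filter; Ph3P=CHCHO, toluene, 60 °C
Reagents that add atoms: (triphenylphosphoranylidene)acetaldehyde, O=CC=P(c1ccccc1)(c1ccccc1)c1ccccc1
Why: MnO2 oxidises only the allylic C4 alcohol, and Wittig olefination with the stabilised formyl ylide should give the E C3=C4 double bond.

Step 10
Reactants: 15 dienal
Product: 16 dienol
Conditions: NaBH4, CeCl3·7H2O, MeOH, −78 °C
Reagents that add atoms: none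
Why: Luche 1,2-reduction of the dienal leaves the lactone and the diene intact.

Step 11
Reactants: 16 dienol
Product: 17 vinyl epoxide
Conditions: Ti(OiPr)4, L-(+)-DET, t-BuOOH, 4 Å MS, CH2Cl2, −25 °C
Reagents that add atoms: tert-butyl hydroperoxide, CC(C)(C)OO
Why: Sharpless asymmetric epoxidation of the E-allylic alcohol under reagent control gives the (3S,4S) epoxide; the other alkene has no allylic hydroxyl.

Step 12
Reactants: 17 vinyl epoxide
Product: 18 bicyclic triol
Conditions: CSA (cat.), CH2Cl2, 0 °C → rt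
Reagents that add atoms: none
Why: acid-catalysed 6-exo opening of the vinyl epoxide at the allylic C4 by the C8 tertiary alcohol, with inversion, closes the dihydropyran and fixes C4 and C3.

Step 13
Reactants: 18 bicyclic triol
Product: 19 acetonide alcohol
Conditions: Me2C(OMe)2, PPTS, acetone, rt
Reagents that add atoms: 2,2-dimethoxypropane, COC(C)(C)OC
Why: only the terminal 1,2-diol (C2/C3) can form a dioxolane, which leaves the C9 primary alcohol free.

Step 14
Reactants: 19 acetonide alcohol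
Product: 20 bicyclic aldehyde
Conditions: Dess–Martin periodinane, NaHCO3, CH2Cl2, rt
Reagents that add atoms: none
Why: Dess–Martin oxidation of the neopentyl primary alcohol gives a non-enolisable aldehyde.

Step 15
Reactants: 21 7-methyl-1,4-dioxaspiro[4.5]decan-8-one
Product: 23 enone ketal, via silyl enol ether 22 (not isolated)
Conditions: TMSCl, NaI, Et3N, MeCN, rt; then Pd(OAc)2, MeCN, rt
Reagents that add atoms: none
Why: the thermodynamic (more substituted) silyl enol ether undergoes Saegusa–Ito dehydrogenation to the 2-methyl enone.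

Step 16
Reactants: 23 enone ketal
Product: 24 allylic alcohol
Conditions: (R)-Me-CBS (0.1 equiv), BH3·SMe2, THF, −40 °C
Reagents that add atoms: none
Why: Corey–Bakshi–Shibata reduction, with the α-methyl vinyl side as the large group, should give the (S)-alcohol that becomes C14.

Step 17
Reactants: 24 allylic alcohol
Product: 25 hydroxy enone
Conditions: PPTS, acetone/H2O, 40 °C
Reagents that add atoms: water, O
Why: mild ketal hydrolysis unveils the C11 ketone and puts the alkene (C10=C1) in conjugation.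

Step 18
Reactants: 25 hydroxy enone
Product: 26 silyloxy enone
Conditions: TESCl, imidazole, DMF, 0 °C
Reagents that add atoms: chlorotriethylsilane, CC[Si](Cl)(CC)CC
Why: silylation protects the C14 alcohol.

Step 19
Reactants: 26 silyloxy enone
Product: 28 bromo enone, via dibromide 27 (not isolated)
Conditions: Br2, CH2Cl2, 0 °C; then Et3N
Reagents that add atoms: bromine, BrBr
Why: bromination–dehydrobromination of the enone (E1cB loss of HBr from the α-carbon) gives the α-bromo enone with bromine on C10.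

Step 20
Reactants: 28 bromo enone
Product: 29 bromo ketal
Conditions: TMSOCH2CH2OTMS, TMSOTf (cat.), CH2Cl2, −78 → −20 °C
Reagents that add atoms: 1,2-bis(trimethylsilyloxy)ethane, C[Si](C)(C)OCCO[Si](C)(C)C
Why: Noyori ketalisation masks the ketone without acid strong enough to cleave the silyl ether.

Step 21
Reactants: 29 bromo ketal; 20 bicyclic aldehyde
Product: 31 C9 carbinol, via vinyllithium 30 (not isolated)
Conditions: t-BuLi (2 equiv), THF, −78 °C; then 20, −78 °C
Reagents that add atoms: none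
Why: bromine–lithium exchange gives the α-keto vinyl anion equivalent, which adds to the non-enolisable aldehyde faster than to the lactone; C9 should be set by a Cornforth-type approach (C=O anti to the C8–O bond, attack anti to the axial C8–C17 bond).

Step 22
Reactants: 31 C9 carbinol
Product: 32 tetraol enone
Conditions: 1 M HCl, THF, 0 °C → rt
Reagents that add atoms: water, O
Why: one acidic hydrolysis removes the acetonide, the dioxolane and the TES group and regenerates the ring-A enone.

Step 23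
Reactants: 32 tetraol enone
Product: 33 tetrakis-TES ether
Conditions: TESOTf, 2,6-lutidine, CH2Cl2, −78 → 0 °C
Reagents that add atoms: triethylsilyl triflate, CC[Si](CC)(CC)OS(=O)(=O)C(F)(F)F
Why: exhaustive silylation gives ether-type groups at O3, O9 and O14 that cannot leave from a ketyl or an enolate as an acetate would.

Step 24
Reactants: 33 tetrakis-TES ether
Product: 34 enone aldehyde
Conditions: (COCl)2, DMSO, CH2Cl2, −78 → −40 °C; Et3N
Reagents that add atoms: none
Why: under Swern conditions the single primary TES ether is cleaved and oxidised to the aldehyde, while secondary TES ethers stay.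

Step 25
Reactants: 34 enone aldehyde
Product: 36 tricyclic ketone, via samarium enolate 35 (not isolated)
Conditions: SmI2 (2.5 equiv), HMPA, t-BuOH, THF (high dilution), −78 → −20 °C
Reagents that add atoms: none
Why: SmI2/HMPA reduces the α-silyloxy aldehyde to a Sm(III) ketyl, which as a nucleophilic radical adds to C1, the β-carbon of the ring-A enone; a second electron turns the α-keto radical into enolate 35, which t-BuOH protonates at C10. The closest known reaction type is the SmI2-mediated ketyl–olefin (aldehyde–enone) reductive cyclisation used for medium rings and quaternary carbons. The oxocane C1–C2–C3–C4–O–C8–C9–C10, and with it the ten-membered carbocycle, closes in the 8-endo-trig radical mode because the cis C4 and C8 arms of the dihydropyran hold aldehyde and enone face to face. C1 is expected from attack on the enone face that keeps ring A on the convex side of the bicyclo[5.3.1] array, C2 from the outward position of the bulky samarium-bound oxygen on the forming ring, and C10 from protonation anti to the axial C15 methyl, which is also the thermodynamic trans ring fusion. The step needs ketyl formation before enone reduction (α-alkoxy aldehyde versus tetrasubstituted enone), attack at C1 and not 7-exo at C10 (radical polarity), and protonation of 35 faster than β-elimination of the C9 silyloxy group (poor leaving group, proton source present).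

Step 26
Reactants: 36 tricyclic ketone
Product: 37 TBS ether
Conditions: TBSOTf, 2,6-lutidine, CH2Cl2, 0 °C → rt
Reagents that add atoms: tert-butyldimethylsilyl triflate, CC(C)(C)[Si](C)(C)OS(=O)(=O)C(F)(F)F
Why: silylation of the only free hydroxyl (C2) with a group more robust than TES lets O3, O9 and O14 be unmasked and acetylated later while O2 stays covered.

Step 27
Reactants: 37 TBS ether
Product: 38 allylic chloride
Conditions: Ca(OCl)2, CO2 (s), CH2Cl2/H2O, 0 °C
Reagents that add atoms: calcium hypochlorite, [Ca+2].[O-]Cl.[O-]Cl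
Why: ene-type chlorination of the trisubstituted C5=C6 alkene by HOCl should place chlorine on C6 from the exo face (opposite the C3–C2–C1–C10–C9 bridge) with proton loss from C16, giving the exocyclic C5=C16 bond; no other alkene is present at this stage.

Step 28
Reactants: 38 allylic chloride
Product: 39 methylene compound
Conditions: Zn, CH2Br2, TiCl4, THF/CH2Cl2, 0 °C → rt
Reagents that add atoms: dibromomethane, BrCBr
Why: Takai–Lombardo methylenation is non-basic, so the C11 ketone is converted without epimerisation at C10 or β-elimination of the C9 silyloxy group, and the lactone is not attacked.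

Step 29
Reactants: 39 methylene compound
Product: 40 triol
Conditions: HF·pyridine, pyridine, THF, 0 °C
Reagents that add atoms: none
Why: buffered HF cleaves the three TES ethers much faster than the hindered secondary TBS ether at O2.

Step 30
Reactants: 40 triol
Product: 41 triacetate
Conditions: Ac2O, DMAP, pyridine, rt
Reagents that add atoms: acetic anhydride, CC(=O)OC(C)=O
Why: DMAP-catalysed acetylation esterifies O3, O9 and O14 while O2 stays silylated.

Step 31
Reactants: 41 triacetate
Product: 42 target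
Conditions: HF·pyridine (excess), THF, rt
Reagents that add atoms: none
Why: fluoride-mediated desilylation under acidic conditions frees the C2 hydroxyl without acyl migration or damage to the lactone, the acetates or the allylic chloride.

**Compound list**

1 | tert-butyl (2R)-2-hydroxypropanoate | C[C@@H](O)C(=O)OC(C)(C)C | starting material
2 | tert-butyl (2R)-2-[(trifluoromethanesulfonyl)oxy]propanoate | C[C@@H](OS(=O)(=O)C(F)(F)F)C(=O)OC(C)(C)C | intermediate
3 | methyl (triphenyl-λ5-phosphanylidene)acetate | COC(=O)C=P(c1ccccc1)(c1ccccc1)c1ccccc1 | starting material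
4 | [(3S)-4-tert-butoxy-1-methoxy-3-methyl-1,4-dioxobutan-2-yl]triphenylphosphonium triflate (C2 epimers) | COC(=O)C([C@@H](C)C(=O)OC(C)(C)C)[P+](c1ccccc1)(c1ccccc1)c1ccccc1.[O-]S(=O)(=O)C(F)(F)F | intermediate
5 | 4-tert-butyl 1-methyl (3S)-3-methyl-2-(triphenyl-λ5-phosphanylidene)butanedioate | COC(=O)C([C@@H](C)C(=O)OC(C)(C)C)=P(c1ccccc1)(c1ccccc1)c1ccccc1 | intermediate
6 | 4-methylfuran-2(5H)-one | CC1=CC(=O)OC1 | starting material
7 | 4-methyl-2,5-dihydrofuran-2-ol | CC1=CC(O)OC1 | intermediate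
8 | 4-tert-butyl 1-methyl (2E,3R)-2-[(2Z)-4-hydroxy-3-methylbut-2-en-1-ylidene]-3-methylbutanedioate | COC(=O)/C(=C/C=C(C)\CO)[C@@H](C)C(=O)OC(C)(C)C | intermediate
9 | 4-tert-butyl 1-methyl (2E,3R)-3-methyl-2-{(2Z)-3-methyl-4-[(triethylsilyl)oxy]but-2-en-1-ylidene}butanedioate | COC(=O)/C(=C/C=C(C)\CO[Si](CC)(CC)CC)[C@@H](C)C(=O)OC(C)(C)C | intermediate
10 | tert-butyl (2R,3E,5Z)-3-(hydroxymethyl)-2,6-dimethyl-7-[(triethylsilyl)oxy]hepta-3,5-dienoate | OC/C(=C/C=C(C)\CO[Si](CC)(CC)CC)[C@@H](C)C(=O)OC(C)(C)C | intermediate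
11 | tert-butyl (2R)-2-[(2R,3R)-2-(hydroxymethyl)-3-{(1Z)-2-methyl-3-[(triethylsilyl)oxy]prop-1-en-1-yl}oxiran-2-yl]propanoate | OC[C@]1(O[C@@H]1/C=C(C)\CO[Si](CC)(CC)CC)[C@@H](C)C(=O)OC(C)(C)C | intermediate
12 | (3R,4R,5S)-4-hydroxy-4-(hydroxymethyl)-3-methyl-5-{(1Z)-2-methyl-3-[(triethylsilyl)oxy]prop-1-en-1-yl}oxolan-2-one | OC[C@@]1(O)[C@H](/C=C(C)\CO[Si](CC)(CC)CC)OC(=O)[C@@H]1C | intermediate
13 | (3R,4R,5S)-4-hydroxy-4-(hydroxymethyl)-5-[(1Z)-3-hydroxy-2-methylprop-1-en-1-yl]-3-methyloxolan-2-one | OC[C@@]1(O)[C@H](/C=C(C)\CO)OC(=O)[C@@H]1C | intermediate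
14 | (2Z)-3-[(2S,3R,4R)-3-hydroxy-3-(hydroxymethyl)-4-methyl-5-oxooxolan-2-yl]-2-methylprop-2-enal | OC[C@@]1(O)[C@H](/C=C(C)\C=O)OC(=O)[C@@H]1C | intermediate
15 | (2E,4Z)-5-[(2S,3R,4R)-3-hydroxy-3-(hydroxymethyl)-4-methyl-5-oxooxolan-2-yl]-4-methylpenta-2,4-dienal | OC[C@@]1(O)[C@H](/C=C(C)\C=C\C=O)OC(=O)[C@@H]1C | intermediate
16 | (3R,4R,5S)-4-hydroxy-5-[(1Z,3E)-5-hydroxy-2-methylpenta-1,3-dien-1-yl]-4-(hydroxymethyl)-3-methyloxolan-2-one | OC[C@@]1(O)[C@H](/C=C(C)\C=C\CO)OC(=O)[C@@H]1C | intermediate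
17 | (3R,4R,5S)-4-hydroxy-4-(hydroxymethyl)-5-{(1Z)-2-[(2S,3S)-3-(hydroxymethyl)oxiran-2-yl]prop-1-en-1-yl}-3-methyloxolan-2-one | OC[C@@]1(O)[C@H](/C=C(C)\[C@@H]2O[C@H]2CO)OC(=O)[C@@H]1C | intermediate
18 | (3R,3aR,5R,7aS)-5-[(1S)-1,2-dihydroxyethyl]-3a-(hydroxymethyl)-3,6-dimethyl-3,3a,5,7a-tetrahydro-2H-furo[3,2-b]pyran-2-one | OC[C@@]13O[C@H](C(C)=C[C@@H]1OC(=O)[C@@H]3C)[C@@H](O)CO | intermediate
19 | (3R,3aR,5R,7aS)-5-[(4S)-2,2-dimethyl-1,3-dioxolan-4-yl]-3a-(hydroxymethyl)-3,6-dimethyl-3,3a,5,7a-tetrahydro-2H-furo[3,2-b]pyran-2-one | OC[C@@]13O[C@H](C(C)=C[C@@H]1OC(=O)[C@@H]3C)[C@@H]4COC(C)(C)O4 | intermediate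
20 | (3R,3aS,5R,7aS)-5-[(4S)-2,2-dimethyl-1,3-dioxolan-4-yl]-3,6-dimethyl-2-oxo-2,3,5,7a-tetrahydro-3aH-furo[3,2-b]pyran-3a-carbaldehyde | O=C[C@@]13O[C@H](C(C)=C[C@@H]1OC(=O)[C@@H]3C)[C@@H]4COC(C)(C)O4 | intermediate
21 | 7-methyl-1,4-dioxaspiro[4.5]decan-8-one (racemic) | CC1CC2(CCC1=O)OCCO2 | starting material
22 | trimethyl[(7-methyl-1,4-dioxaspiro[4.5]dec-7-en-8-yl)oxy]silane | CC1=C(O[Si](C)(C)C)CCC2(C1)OCCO2 | intermediate
23 | 7-methyl-1,4-dioxaspiro[4.5]dec-6-en-8-one | CC1=CC2(CCC1=O)OCCO2 | intermediate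
24 | (8S)-7-methyl-1,4-dioxaspiro[4.5]dec-6-en-8-ol | CC1=CC2(CC[C@@H]1O)OCCO2 | intermediate
25 | (4S)-4-hydroxy-3-methylcyclohex-2-en-1-one | CC1=CC(=O)CC[C@@H]1O | intermediate
26 | (4S)-3-methyl-4-[(triethylsilyl)oxy]cyclohex-2-en-1-one | CC1=CC(=O)CC[C@@H]1O[Si](CC)(CC)CC | intermediate
27 | (4S)-2,3-dibromo-3-methyl-4-[(triethylsilyl)oxy]cyclohexan-1-one (diastereomers) | CC1(Br)C(Br)C(=O)CC[C@@H]1O[Si](CC)(CC)CC | intermediate
28 | (4S)-2-bromo-3-methyl-4-[(triethylsilyl)oxy]cyclohex-2-en-1-one | CC1=C(Br)C(=O)CC[C@@H]1O[Si](CC)(CC)CC | intermediate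
29 | {[(8S)-6-bromo-7-methyl-1,4-dioxaspiro[4.5]dec-6-en-8-yl]oxy}triethylsilane | CC1=C(Br)C2(CC[C@@H]1O[Si](CC)(CC)CC)OCCO2 | intermediate
30 | [(8S)-7-methyl-8-[(triethylsilyl)oxy]-1,4-dioxaspiro[4.5]dec-6-en-6-yl]lithium | CC1=C([Li])C2(CC[C@@H]1O[Si](CC)(CC)CC)OCCO2 | intermediate
31 | (9S)-9-hydroxy-1,2-seco compound: ring-A C11 ethylene ketal, 14-O-TES, 1(10)-ene, joined at C9 to the dihydropyran–lactone bearing the 2,3-acetonide (centres as in the target) | CC1=C([C@H](O)[C@@]34O[C@H](C(C)=C[C@@H]3OC(=O)[C@@H]4C)[C@@H]5COC(C)(C)O5)C2(CC[C@@H]1O[Si](CC)(CC)CC)OCCO2 | intermediate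
32 | 2,3,9,14-tetrahydroxy-1,2-seco enone (C11 ketone, 1(10)-ene, 5-ene; centres as in the target) | CC1=C([C@H](O)[C@@]23O[C@H](C(C)=C[C@@H]2OC(=O)[C@@H]3C)[C@@H](O)CO)C(=O)CC[C@@H]1O | intermediate
33 | 2,3,9,14-tetrakis-O-(triethylsilyl) derivative of 32 | CC1=C([C@H](O[Si](CC)(CC)CC)[C@@]23O[C@H](C(C)=C[C@@H]2OC(=O)[C@@H]3C)[C@@H](O[Si](CC)(CC)CC)CO[Si](CC)(CC)CC)C(=O)CC[C@@H]1O[Si](CC)(CC)CC | intermediate
34 | 1,2-seco enone with C2 aldehyde and 3,9,14-tris-O-TES groups | CC1=C([C@H](O[Si](CC)(CC)CC)[C@@]23O[C@H](C(C)=C[C@@H]2OC(=O)[C@@H]3C)[C@@H](O[Si](CC)(CC)CC)C=O)C(=O)CC[C@@H]1O[Si](CC)(CC)CC | intermediate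
35 | bis-samarium(III) species: C10=C11 enolate and C2 alkoxide of the cyclised skeleton | I[Sm](I)OC1CC[C@H](O[Si](CC)(CC)CC)[C@@]2(C)C=1[C@H](O[Si](CC)(CC)CC)[C@@]13O[C@H](C(C)=C[C@@H]1OC(=O)[C@@H]3C)[C@@H](O[Si](CC)(CC)CC)[C@@H]2O[Sm](I)I | intermediate
36 | 2-hydroxy-3,9,14-tris(triethylsilyloxy)-11-oxo-20-nor-4,8-epoxybriar-5-ene 19,7-lactone (centres as in the target) | O=C1CC[C@H](O[Si](CC)(CC)CC)[C@@]2(C)[C@H]1[C@H](O[Si](CC)(CC)CC)[C@@]13O[C@H](C(C)=C[C@@H]1OC(=O)[C@@H]3C)[C@@H](O[Si](CC)(CC)CC)[C@@H]2O | intermediate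
37 | 2-O-(tert-butyldimethylsilyl) ether of 36 | O=C1CC[C@H](O[Si](CC)(CC)CC)[C@@]2(C)[C@H]1[C@H](O[Si](CC)(CC)CC)[C@@]13O[C@H](C(C)=C[C@@H]1OC(=O)[C@@H]3C)[C@@H](O[Si](CC)(CC)CC)[C@@H]2O[Si](C)(C)C(C)(C)C | intermediate
38 | 6-chloro-5(16)-ene derived from 37 (C11 ketone kept) | O=C1CC[C@H](O[Si](CC)(CC)CC)[C@@]2(C)[C@H]1[C@H](O[Si](CC)(CC)CC)[C@@]13O[C@H](C(=C)[C@H](Cl)[C@@H]1OC(=O)[C@@H]3C)[C@@H](O[Si](CC)(CC)CC)[C@@H]2O[Si](C)(C)C(C)(C)C | intermediate
39 | 6-chloro-5(16),11(20)-diene with 2-O-TBS and 3,9,14-tris-O-TES groups | C=C1CC[C@H](O[Si](CC)(CC)CC)[C@@]2(C)[C@H]1[C@H](O[Si](CC)(CC)CC)[C@@]13O[C@H](C(=C)[C@H](Cl)[C@@H]1OC(=O)[C@@H]3C)[C@@H](O[Si](CC)(CC)CC)[C@@H]2O[Si](C)(C)C(C)(C)C | intermediate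
40 | 3,9,14-triol with 2-O-TBS group | C=C1CC[C@H](O)[C@@]2(C)[C@H]1[C@H](O)[C@@]13O[C@H](C(=C)[C@H](Cl)[C@@H]1OC(=O)[C@@H]3C)[C@@H](O)[C@@H]2O[Si](C)(C)C(C)(C)C | intermediate
41 | 3,9,14-triacetate with 2-O-TBS group | C=C1CC[C@H](OC(C)=O)[C@@]2(C)[C@H]1[C@H](OC(C)=O)[C@@]13O[C@H](C(=C)[C@H](Cl)[C@@H]1OC(=O)[C@@H]3C)[C@@H](OC(C)=O)[C@@H]2O[Si](C)(C)C(C)(C)C | intermediate
42 | 3,9,14-triacetoxy-6-chloro-2-hydroxy-4,8-epoxybriara-5(16),11(20)-diene 19,7-lactone | C=C1CC[C@H](OC(C)=O)[C@@]2(C)[C@H]1[C@H](OC(C)=O)[C@@]13O[C@H](C(=C)[C@H](Cl)[C@@H]1OC(=O)[C@@H]3C)[C@@H](OC(C)=O)[C@@H]2O | target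

**Summary**

Total steps: 31. Longest linear sequence: 24 steps (steps 1, 2, 4–14, 21–31).

Steps most likely to fail:

1. Step 25. The ketyl may add to the wrong face of the enone (C1 epimer), because allylic strain between the C9 substituents and the C15 methyl can turn the tether to the other face. The aldehyde may also be simply reduced, or the C9 silyloxy group may be lost from the samarium enolate. Fallback, a neutral tin-mediated radical macrocyclisation: starting from 34, PhSeSiMe3 with catalytic ZnI2 adds to the aldehyde to give the O-trimethylsilyl hemiselenoacetal F1. Slow addition of Bu3SnH/AIBN in benzene at 80 °C generates the α-silyloxy alkyl radical, which closes 8-endo on the enone, and hydrogen-atom transfer at C10 (no enolate) gives the 2-O-trimethylsilyl ether F2. Citric acid in MeOH removes the trimethylsilyl group and the route is rejoined at 36.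

2. Step 21. Facial selectivity at C9 may be poor or reversed, and the lactone may compete for the vinyllithium. Fallback, a redox correction: starting from 31 (as the C9 epimer or mixture), Dess–Martin oxidation gives the C9 ketone F3. Luche reduction at −78 °C then delivers hydride along the trajectory the vinyl group had taken, which should give the (9S)-alcohol, and the route is rejoined at 31.

3. Step 27. Chlorination of the alkene flanked by two allylic C–O bonds may be slow, occur on the wrong face, or lose the proton from C4 instead of C16. Fallback, a two-step allylic transposition: starting from 37, SeO2/t-BuOOH in CH2Cl2 at rt oxidises the C16 methyl to the C16 allylic alcohol F4. SOCl2 in Et2O at 0 °C then gives the rearranged chloride by SNi′ delivery to C6 from the exo face, and the route is rejoined at 38.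

Further compounds
F1 | step 25 | O-trimethylsilyl hemiselenoacetal of 34 (C2 epimers) | CC1=C([C@H](O[Si](CC)(CC)CC)[C@@]23O[C@H](C(C)=C[C@@H]2OC(=O)[C@@H]3C)[C@@H](O[Si](CC)(CC)CC)C(O[Si](C)(C)C)[Se]c2ccccc2)C(=O)CC[C@@H]1O[Si](CC)(CC)CC
F2 | step 25 | 2-O-trimethylsilyl ether of 36 | O=C1CC[C@H](O[Si](CC)(CC)CC)[C@@]2(C)[C@H]1[C@H](O[Si](CC)(CC)CC)[C@@]13O[C@H](C(C)=C[C@@H]1OC(=O)[C@@H]3C)[C@@H](O[Si](CC)(CC)CC)[C@@H]2O[Si](C)(C)C
F3 | step 21 | C9 ketone derived from 31 | CC1=C(C(=O)[C@@]34O[C@H](C(C)=C[C@@H]3OC(=O)[C@@H]4C)[C@@H]5COC(C)(C)O5)C2(CC[C@@H]1O[Si](CC)(CC)CC)OCCO2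
F4 | step 27 | C16 allylic alcohol derived from 37 | O=C1CC[C@H](O[Si](CC)(CC)CC)[C@@]2(C)[C@H]1[C@H](O[Si](CC)(CC)CC)[C@@]13O[C@H](C(CO)=C[C@@H]1OC(=O)[C@@H]3C)[C@@H](O[Si](CC)(CC)CC)[C@@H]2O[Si](C)(C)C(C)(C)C
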